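## The problem

The target is an isoflavone: a chromen-4-one (rings A and C) with hydrogen on C2 and a 2,4,5-trimethoxyphenyl group (ring B) on C3. It has no stereocentre, so every difficulty is one of regiochemistry and chemoselectivity. Ring A is hexasubstituted: C5–OH, C6–prenyl, C7–OMe, C8–OH, C8a–O1 and C4a–C4. Its four oxygens must be placed so that the ring oxygen O1 lies beside O8, and so that O5 and O8 (para to each other) end free while O7 stays methylated. Three pairs must therefore be told apart: the two ortho oxygens of the ring-A ketone (only one may close ring C), the two phenols O5 and O8, and the single ring-A CH (C6) against the free positions of the more nucleophilic ring B. The prenyl alkene does not tolerate electrophilic oxidants or hydrogenation, and acid can close it onto O5 to a chroman. The 5,8-hydroquinone is easily oxidised to the quinone, above all in base. The pyranone with its unsubstituted C2 is opened by hot alkali, and five aryl methyl ethers forbid a global Lewis-acid deprotection. The enabling feature is the electron-rich aryl group on C3 beside C2–H. This is the pattern left when the aryl group of a chalcone moves from the β- to the α-carbon, and ring B has methoxy groups para and ortho to C1', which makes it an excellent migrating group.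

## Retrosynthesis

**15 from 14.** The last cut is the O8–CH2 bond of a methoxymethyl (MOM) acetal, so the air-sensitive hydroquinone 15 appears only at the end. Hydrogenolysis is excluded once the prenyl group is present, and Lewis acids would touch the methyl ethers, so a group that leaves with dilute protic acid is used on O8. O5 needs no protection because its hydrogen bond to C4=O makes it inert. The forward step must be mild enough not to protonate the alkene.

**14 from 13, 12 and 11.** The C6–CH2 bond of the prenyl group is cut next. Direct C-prenylation or a cross-coupling at C6 would require an electrophilic substitution that ring B would intercept. A Claisen shift from O5 has only one outcome, since C6 is the only ortho carbon of O5 that bears hydrogen (the other is the ring-fusion carbon C4a) and the para carbon C8 is substituted. Because a [3,3] shift inverts the allyl unit, the ether must be the tertiary 1,1-dimethylallyl ether 13 to deliver a linear prenyl group. Ether 13 comes from alkyne 12 by semi-hydrogenation, and 12 from phenol 11 by copper-catalysed propargylic etherification. All five prenyl carbons thus arrive after the oxidative step.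

**11 from 10 and 9.** This is a protecting-group exchange. Benzyl ethers are needed through the key step because they stand aqueous KOH, the thallium oxidant and hot methanolic HCl. An acetal on O6' could fall off before ring closure and leave two free ortho hydroxyls. At the stage of 9 the only alkene is the pyranone, so hydrogenolysis to 10 is safe. In 10 only the 8-OH is free of chelation, so one equivalent of MOMCl should give 11. Two steps are spent here so that each half of the route has suitable protection.

**9 from 7 through 8 (key disconnection).** The C3–C1' bond and the O1–C2 bond are cut together, leading to the 2'-hydroxychalcone 7. Two neighbouring cuts were weighed. Inserting C2 into a deoxybenzoin needs an arylacetic acid and a Friedel–Crafts or Hoesch acylation of an oxidation-prone tetraoxygenated phenol. Making C3–C1' by cross-coupling to a 3-halochromone costs extra steps and a boronic acid, and is kept as the fallback. The aryl shift needs only a chalcone, one condensation away from two simple carbonyl compounds. The forward reaction must oxidise the enone and not the two electron-rich rings, must find only one free ortho hydroxyl, and must meet no second alkene. The toxic thallium reagent is confined to one step, and the spent TlNO3 precipitates and is filtered off.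

**7 from 5 and 6.** The Cα=Cβ bond is cut by a Claisen–Schmidt condensation. Aldehyde 6 is bought with all three ring-B methoxy groups in place, and ketone 5 carries the complete ring-A oxygen pattern.

**5 from 3 and 4; 3 from 1 through 2.** Two O–benzyl bonds and the C3'–O bond are cut. Elbs hydroxylation of the symmetric ketone 1 can give only one product, since each phenol has one open para position and the two are equivalent. It brings in the fourth oxygen at the first step, where modest conversion costs least. The selective dibenzylation of 3 consumes two equivalents of 4 in one flask. It is the regiochemical decision of the route, because it fixes which ortho oxygen later becomes O1.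

## Roads not taken

Alternative 1: Ring A would be assembled by a Moore ring expansion. Thermolysis of the squaric-ester-derived cyclobutenone A2 opens the four-membered ring to a dienylketene, and 6π electrocyclisation forms the C5–C4a bond and gives hydroquinone A1. Every ring-A substituent, prenyl included, is placed by the order of organometallic additions to the squarate. This avoids a low-converting phenol oxidation, a selective benzylation and a Claisen step, and in regiochemical certainty for ring A it is the better road. Its weakness is that A1 is only ring A. The one remaining CH, crowded between OH and OMOM, must still be acylated with an arylacetyl unit in the presence of an acid-sensitive prenyl group. The two hydroquinone hydroxyls must be differentiated, ring C must be closed through the correct oxygen, and C2 must be added. The chosen plan sets against this that the acetyl group and three of the four oxygens are bought in 1, and that rings B and C follow in two steps from aldehyde 6 with no Friedel–Crafts chemistry on a prenylated arene.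

Alternative 2: Ring C would be closed by an aryne annulation. CsF releases a 3-methoxyaryne from silyl triflate A4. The enolate oxygen of hydroxyacrylate A5 adds at C8a, and the aryl anion at C4a attacks the ester, giving isoflavone A3 with the O1–C8a and C4–C4a bonds formed. This is the most convergent road and needs no heavy-metal oxidant, and the methoxy group next to the aryne directs the addition correctly. In those respects it is better than the chosen plan. However, A3 has no oxygen on C8 and a methyl ether on O5. A chelation-controlled demethylation next to a prenyl group and a late para-hydroxylation of a base-labile, alkene-bearing isoflavone would still be required. The pentasubstituted precursor A4 is itself a multistep target. C-arylation of the ambident enolate, or an ene reaction of the aryne with the prenyl alkene, could also compete. The chosen plan installs the C8 oxygen in its first step on a simple acetophenone.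

Alternative 3: Ring B would be built by a Dötz benzannulation. Ethynylchromone A7, the carbene complex (CO)5Cr=C(OMe)C(OMe)=CH2 A8 and one CO ligand combine to form the C1'–C2', C2'–C3' and C5'–C6' bonds and give phenol A6, which needs only O-methylation and MOM removal. It offers a differentiated 2'-oxygen and a short end game, and it avoids thallium. Its weakness is that the key step builds the one ring that can be bought complete as aldehyde 6. Substrate A7 already contains the whole prenylated ring A and ring C, so none of the hard problems is removed. The alkyne is electron-poor, chromium is stoichiometric, and the oxidative release of the arene threatens the para-methoxyphenol and the prenyl group. The chosen plan is shorter and uses the key step where the molecule is difficult.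

Key step: step 4

Assumption: in the dibenzylation of 3 the hydroxyl that stays free is taken to be the 2'-OH between the acetyl group and O3', as hydrogen bonding and buttressing predict; the stereocentre of acetal 8 is racemic and is erased within step 4.

## Route

Step 1
Reactants: 1 1-(2,6-dihydroxy-4-methoxyphenyl)ethanone
Product: 3 1-(2,3,6-trihydroxy-4-methoxyphenyl)ethanone, via potassium aryl sulfate 2 (not isolated)
Conditions: K2S2O8 (1 equiv), aq KOH, 10–20 °C; acidify, wash out unreacted 1; then aq HCl, 90 °C, under N2
Reagents that add atoms: potassium peroxodisulfate, [K+].[K+].[O-]S(=O)(=O)OOS(=O)(=O)[O-]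
Why: Elbs persulfate oxidation: the phenolate attacks the peroxide oxygen through its para carbon, and acid hydrolysis of the aryl sulfate 2 frees the new phenol. The two hydroxyls of 1 are equivalent and each has one open para position, so only one regioisomer can form; unreacted 1 is recovered.

Step 2
Reactants: 3 1-(2,3,6-trihydroxy-4-methoxyphenyl)ethanone; 4 benzyl bromide (two equivalents are consumed)
Product: 5 1-[3,6-bis(benzyloxy)-2-hydroxy-4-methoxyphenyl]ethanone
Conditions: BnBr (2.1 equiv), K2CO3, acetone, reflux, under N2
Reagents that add atoms: benzyl bromide (the second equivalent, the same compound as 4), BrCc1ccccc1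
Why: Twofold Williamson etherification in which each of two molecules of benzyl bromide delivers one benzyl group. The 3'-OH is the only hydroxyl not hydrogen-bonded to the acetyl group, and of the two hydroxyls ortho to the ketone the 6'-OH, flanked by hydrogen, is the more accessible; whichever of these two reacts first, the second benzyl group should go to the other, while the 2'-OH, buttressed between acetyl and benzyloxy, holds the sole chelate and resists weak base. The assignment would be checked by NOE contacts of H-5' to both OCH3 and OCH2Ph.

Step 3
Reactants: 5 1-[3,6-bis(benzyloxy)-2-hydroxy-4-methoxyphenyl]ethanone; 6 2,4,5-trimethoxybenzaldehyde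
Product: 7 (E)-1-[3,6-bis(benzyloxy)-2-hydroxy-4-methoxyphenyl]-3-(2,4,5-trimethoxyphenyl)prop-2-en-1-one
Conditions: KOH, EtOH–THF, rt
Reagents that add atoms: none
Why: Claisen–Schmidt condensation of a methyl ketone with a non-enolisable aldehyde; E1cB loss of water gives the conjugated E-enone. In strong base the 2'-oxido chalcone does not close to the flavanone, and benzyl ethers are inert.

Step 4
Reactants: 7 (E)-1-[3,6-bis(benzyloxy)-2-hydroxy-4-methoxyphenyl]-3-(2,4,5-trimethoxyphenyl)prop-2-en-1-one
Product: 9 5,8-bis(benzyloxy)-7-methoxy-3-(2,4,5-trimethoxyphenyl)chromen-4-one, via dimethyl acetal 8 (not isolated)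
Conditions: Tl(NO3)3·3H2O (1.1 equiv), MeOH–HC(OMe)3, rt; filter TlNO3; then 10% HCl in MeOH, reflux
Reagents that add atoms: none
Why: This is the oxidative 1,2-aryl rearrangement of a 2'-hydroxychalcone by trivalent thallium, the standard thallium trinitrate route to isoflavones. Methanol and the electrophilic metal add across the enone double bond, the metal on the α-carbon and the methoxy group on the benzylic β-carbon. Loss of monovalent thallium is assisted by the aryl ring, which bridges as a phenonium ion and ends on the α-carbon (new C3–C1' bond), and the resulting methoxy-stabilised β-oxocarbenium ion is trapped by methanol as the racemic acetal 8. Hot methanolic HCl regenerates the oxocarbenium ion, the free 2'-hydroxyl adds to it in a six-membered 6-exo-trig closure (new O1–C2 bond), and loss of methanol gives the pyranone, erasing the only stereocentre. Aryl rather than aroyl migration is secured by the methoxy groups para and ortho to the migrating carbon. The direction of ring closure is secured because only the hydroxyl beside the future C8 oxygen is free while O6' is benzylated. Chemoselectivity for the enone over the two electron-rich rings rests on using about one equivalent of oxidant at room temperature. Benzyl ethers tolerate both oxidant and acid, and no other alkene is present because the prenyl group is introduced later.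

Step 5
Reactants: 9 5,8-bis(benzyloxy)-7-methoxy-3-(2,4,5-trimethoxyphenyl)chromen-4-one
Product: 10 5,8-dihydroxy-7-methoxy-3-(2,4,5-trimethoxyphenyl)chromen-4-one
Conditions: H2 (1 atm), 10% Pd/C, EtOAc–MeOH, rt
Reagents that add atoms: none
Why: Hydrogenolysis of aryl benzyl ethers, which is much faster than reduction of the pyranone double bond at one atmosphere. The hydroquinone 10 would be kept under inert gas and used at once.

Step 6
Reactants: 10 5,8-dihydroxy-7-methoxy-3-(2,4,5-trimethoxyphenyl)chromen-4-one
Product: 11 5-hydroxy-7-methoxy-8-(methoxymethoxy)-3-(2,4,5-trimethoxyphenyl)chromen-4-one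
Conditions: MOMCl (1.1 equiv), iPr2NEt, CH2Cl2, 0 °C
Reagents that add atoms: chloromethyl methyl ether, COCCl
Why: Selective O-alkylation: the 5-OH is held in a hydrogen bond to C4=O and is a poor nucleophile, so one equivalent of the chloride should react only at the 8-OH.

Step 7
Reactants: 11 5-hydroxy-7-methoxy-8-(methoxymethoxy)-3-(2,4,5-trimethoxyphenyl)chromen-4-one
Product: 12 7-methoxy-8-(methoxymethoxy)-5-(2-methylbut-3-yn-2-yloxy)-3-(2,4,5-trimethoxyphenyl)chromen-4-one
Conditions: 3-chloro-3-methylbut-1-yne, DBU, CuCl2·2H2O (1 mol %), MeCN, 0 °C to rt
Reagents that add atoms: 3-chloro-3-methylbut-1-yne, CC(C)(Cl)C#C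
Why: Copper-catalysed propargylic etherification: a copper acetylide ionises to an allenylidene-type electrophile that the phenoxide attacks at the tertiary carbon. The amidine base fully deprotonates the chelated 5-OH, the only free hydroxyl; the method is established for ortho-acylphenols.

Step 8
Reactants: 12 7-methoxy-8-(methoxymethoxy)-5-(2-methylbut-3-yn-2-yloxy)-3-(2,4,5-trimethoxyphenyl)chromen-4-one
Product: 13 7-methoxy-8-(methoxymethoxy)-5-(2-methylbut-3-en-2-yloxy)-3-(2,4,5-trimethoxyphenyl)chromen-4-one
Conditions: H2 (1 atm), Pd/CaCO3 poisoned with Pb(OAc)2 (Lindlar catalyst), quinoline, EtOAc, rt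
Reagents that add atoms: none
Why: Lindlar semi-hydrogenation of a terminal alkyne stops at the vinyl group; the pyranone double bond and the aryl ethers are not reduced on the poisoned catalyst.

Step 9
Reactants: 13 7-methoxy-8-(methoxymethoxy)-5-(2-methylbut-3-en-2-yloxy)-3-(2,4,5-trimethoxyphenyl)chromen-4-one
Product: 14 5-hydroxy-7-methoxy-8-(methoxymethoxy)-6-(3-methylbut-2-enyl)-3-(2,4,5-trimethoxyphenyl)chromen-4-one
Conditions: PhNEt2, 130 °C, under N2
Reagents that add atoms: none
Why: Aromatic Claisen rearrangement: the [3,3] shift joins the terminal CH2 of the tertiary allyl ether to C6, the only ortho carbon bearing hydrogen, and tautomerisation restores the chelated 5-OH, so the linear prenyl group results directly. C8 is substituted, so no para product can form, and the basic solvent suppresses ionisation of the ether.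

Step 10
Reactants: 14 5-hydroxy-7-methoxy-8-(methoxymethoxy)-6-(3-methylbut-2-enyl)-3-(2,4,5-trimethoxyphenyl)chromen-4-one
Product: 15 5,8-dihydroxy-7-methoxy-6-(3-methylbut-2-enyl)-3-(2,4,5-trimethoxyphenyl)chromen-4-one
Conditions: 3 M aq HCl, MeOH, 40 °C, under N2
Reagents that add atoms: none
Why: Acid-catalysed acetal cleavage of the MOM ether, standard for prenylated flavonoids. Dilute acid at low temperature should leave the trisubstituted alkene, the methyl ethers and the pyranone untouched.

## Compound list

1 | 1-(2,6-dihydroxy-4-methoxyphenyl)ethanone (2',6'-dihydroxy-4'-methoxyacetophenone) | CC(=O)c1c(O)cc(OC)cc1O | starting material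
2 | potassium 3-acetyl-2,4-dihydroxy-6-methoxyphenyl sulfate | CC(=O)c1c(O)cc(OC)c(OS(=O)(=O)[O-])c1O.[K+] | intermediate
3 | 1-(2,3,6-trihydroxy-4-methoxyphenyl)ethanone | CC(=O)c1c(O)cc(OC)c(O)c1O | intermediate
4 | benzyl bromide | BrCc1ccccc1 | starting material
5 | 1-[3,6-bis(benzyloxy)-2-hydroxy-4-methoxyphenyl]ethanone | CC(=O)c1c(OCc2ccccc2)cc(OC)c(OCc2ccccc2)c1O | intermediate
6 | 2,4,5-trimethoxybenzaldehyde | COc1cc(OC)c(C=O)cc1OC | starting material
7 | (E)-1-[3,6-bis(benzyloxy)-2-hydroxy-4-methoxyphenyl]-3-(2,4,5-trimethoxyphenyl)prop-2-en-1-one | O=C(/C=C/c1cc(OC)c(OC)cc1OC)c1c(O)c(OCc2ccccc2)c(OC)cc1OCc1ccccc1 | intermediate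
8 | 1-[3,6-bis(benzyloxy)-2-hydroxy-4-methoxyphenyl]-3,3-dimethoxy-2-(2,4,5-trimethoxyphenyl)propan-1-one (racemic) | COC(OC)C(c1cc(OC)c(OC)cc1OC)C(=O)c1c(O)c(OCc2ccccc2)c(OC)cc1OCc1ccccc1 | intermediate
9 | 5,8-bis(benzyloxy)-7-methoxy-3-(2,4,5-trimethoxyphenyl)chromen-4-one | COc1cc(OCc2ccccc2)c2c(=O)c(-c3cc(OC)c(OC)cc3OC)coc2c1OCc1ccccc1 | intermediate
10 | 5,8-dihydroxy-7-methoxy-3-(2,4,5-trimethoxyphenyl)chromen-4-one | COc1cc(O)c2c(=O)c(-c3cc(OC)c(OC)cc3OC)coc2c1O | intermediate
11 | 5-hydroxy-7-methoxy-8-(methoxymethoxy)-3-(2,4,5-trimethoxyphenyl)chromen-4-one | COCOc1c(OC)cc(O)c2c(=O)c(-c3cc(OC)c(OC)cc3OC)coc12 | intermediate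
12 | 7-methoxy-8-(methoxymethoxy)-5-(2-methylbut-3-yn-2-yloxy)-3-(2,4,5-trimethoxyphenyl)chromen-4-one | COCOc1c(OC)cc(OC(C)(C)C#C)c2c(=O)c(-c3cc(OC)c(OC)cc3OC)coc12 | intermediate
13 | 7-methoxy-8-(methoxymethoxy)-5-(2-methylbut-3-en-2-yloxy)-3-(2,4,5-trimethoxyphenyl)chromen-4-one | COCOc1c(OC)cc(OC(C)(C)C=C)c2c(=O)c(-c3cc(OC)c(OC)cc3OC)coc12 | intermediate
14 | 5-hydroxy-7-methoxy-8-(methoxymethoxy)-6-(3-methylbut-2-enyl)-3-(2,4,5-trimethoxyphenyl)chromen-4-one | COCOc1c(OC)c(CC=C(C)C)c(O)c2c(=O)c(-c3cc(OC)c(OC)cc3OC)coc12 | intermediate
15 | 5,8-dihydroxy-7-methoxy-6-(3-methylbut-2-enyl)-3-(2,4,5-trimethoxyphenyl)chromen-4-one | COc1cc(OC)c(-c2coc3c(O)c(OC)c(CC=C(C)C)c(O)c3c2=O)cc1OC | target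

## Step count and risks

Total steps: 10. Longest linear sequence: 10 steps, from 1 to 15; compounds 4 and 6 are bought.

**Step 4 (key step).** The most likely failure is oxidation of the electron-rich rings by trivalent thallium, through aryl thallation or oxidative demethylation of the para-dimethoxy pattern of ring B, in competition with oxythallation of the enone. The acid formed could also close the chalcone to the flavanone before the rearrangement. The fallback uses no oxidant and forms the C3–C1' bond by cross-coupling. It sets out from ketone 5 and comes back at 9. Ketone 5 is heated with N,N-dimethylformamide dimethyl acetal to give (E)-1-[3,6-bis(benzyloxy)-2-hydroxy-4-methoxyphenyl]-3-(dimethylamino)prop-2-en-1-one F1. Iodine in methanol cyclises F1 to 5,8-bis(benzyloxy)-3-iodo-7-methoxychromen-4-one F2. Suzuki–Miyaura coupling of F2 with (2,4,5-trimethoxyphenyl)boronic acid, using Pd(PPh3)4 (zerovalent palladium) and aqueous Na2CO3, gives 9.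

**Step 2.** The two hydroxyls ortho to the ketone may not be discriminated well enough, leading to benzylation at O2' instead of O6' or to over-benzylation. The trihydroxyarene may also be air-oxidised under base. The fallback fixes the regiochemistry by tying up the 2',3'-catechol. It sets out from 3 and comes back at 5. Heating 3 with dichlorodiphenylmethane gives 1-(5-hydroxy-7-methoxy-2,2-diphenyl-1,3-benzodioxol-4-yl)ethanone F3. Benzylation of its only free hydroxyl with 4 and K2CO3 in DMF gives 1-(5-benzyloxy-7-methoxy-2,2-diphenyl-1,3-benzodioxol-4-yl)ethanone F4. Aqueous acetic acid removes the ketal to give 1-(6-benzyloxy-2,3-dihydroxy-4-methoxyphenyl)ethanone F5. One further equivalent of 4 with K2CO3 then benzylates the non-chelated 3'-OH of F5 and gives 5.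

**Step 7.** Etherification of the chelated, peri-carbonyl phenoxide may be slow. Elimination or oligomerisation of the tertiary propargylic chloride, and base-induced opening of the pyranone, could then compete. The fallback replaces copper-propargyl chemistry by a Tsuji–Trost allylic etherification. It sets out from 11 and comes back at 13, skipping 12 and step 8. Phenol 11 is treated with tert-butyl 2-methylbut-3-en-2-yl carbonate and Pd(PPh3)4 (zerovalent palladium) in THF at 0 °C. The cationic π-allyl complex is attacked at its more substituted end under kinetic control. No compound outside the list arises (F0).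

**Step 10.** The acid needed for acetal cleavage may protonate the prenyl alkene, with ring closure onto the neighbouring 5-OH to a chroman. The freed hydroquinone may also be air-oxidised. The fallback removes all acid from the end game by using a fluoride-labile group on O8. It sets out from 10 and comes back at 15. Diol 10 is silylated with triisopropylsilyl chloride and imidazole to give 5-hydroxy-7-methoxy-8-(triisopropylsilyloxy)-3-(2,4,5-trimethoxyphenyl)chromen-4-one F6. The conditions of step 7 give 7-methoxy-5-(2-methylbut-3-yn-2-yloxy)-8-(triisopropylsilyloxy)-3-(2,4,5-trimethoxyphenyl)chromen-4-one F7. The conditions of step 8 give 7-methoxy-5-(2-methylbut-3-en-2-yloxy)-8-(triisopropylsilyloxy)-3-(2,4,5-trimethoxyphenyl)chromen-4-one F8. The conditions of step 9 give 5-hydroxy-7-methoxy-6-(3-methylbut-2-enyl)-8-(triisopropylsilyloxy)-3-(2,4,5-trimethoxyphenyl)chromen-4-one F9. Tetrabutylammonium fluoride buffered with acetic acid in THF at 0 °C then gives 15.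

## Further compounds

F1 | step 4 | (E)-1-[3,6-bis(benzyloxy)-2-hydroxy-4-methoxyphenyl]-3-(dimethylamino)prop-2-en-1-one | CN(C)/C=C/C(=O)c1c(O)c(OCc2ccccc2)c(OC)cc1OCc1ccccc1
F2 | step 4 | 5,8-bis(benzyloxy)-3-iodo-7-methoxychromen-4-one | COc1cc(OCc2ccccc2)c2c(=O)c(I)coc2c1OCc1ccccc1
F3 | step 2 | 1-(5-hydroxy-7-methoxy-2,2-diphenyl-1,3-benzodioxol-4-yl)ethanone | CC(=O)c1c(O)cc(OC)c2OC(c3ccccc3)(c3ccccc3)Oc12
F4 | step 2 | 1-(5-benzyloxy-7-methoxy-2,2-diphenyl-1,3-benzodioxol-4-yl)ethanone | CC(=O)c1c(OCc2ccccc2)cc(OC)c2OC(c3ccccc3)(c3ccccc3)Oc12
F5 | step 2 | 1-(6-benzyloxy-2,3-dihydroxy-4-methoxyphenyl)ethanone | CC(=O)c1c(OCc2ccccc2)cc(OC)c(O)c1O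
F0 | step 7 | none | none
F6 | step 10 | 5-hydroxy-7-methoxy-8-(triisopropylsilyloxy)-3-(2,4,5-trimethoxyphenyl)chromen-4-one | COc1cc(O)c2c(=O)c(-c3cc(OC)c(OC)cc3OC)coc2c1O[Si](C(C)C)(C(C)C)C(C)C
F7 | step 10 | 7-methoxy-5-(2-methylbut-3-yn-2-yloxy)-8-(triisopropylsilyloxy)-3-(2,4,5-trimethoxyphenyl)chromen-4-one | COc1cc(OC(C)(C)C#C)c2c(=O)c(-c3cc(OC)c(OC)cc3OC)coc2c1O[Si](C(C)C)(C(C)C)C(C)C
F8 | step 10 | 7-methoxy-5-(2-methylbut-3-en-2-yloxy)-8-(triisopropylsilyloxy)-3-(2,4,5-trimethoxyphenyl)chromen-4-one | COc1cc(OC(C)(C)C=C)c2c(=O)c(-c3cc(OC)c(OC)cc3OC)coc2c1O[Si](C(C)C)(C(C)C)C(C)C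
F9 | step 10 | 5-hydroxy-7-methoxy-6-(3-methylbut-2-enyl)-8-(triisopropylsilyloxy)-3-(2,4,5-trimethoxyphenyl)chromen-4-one | COc1c(CC=C(C)C)c(O)c2c(=O)c(-c3cc(OC)c(OC)cc3OC)coc2c1O[Si](C(C)C)(C(C)C)C(C)C
A1 | alternative 1 | 3-methoxy-5-(methoxymethoxy)-2-(3-methylbut-2-enyl)benzene-1,4-diol | Oc1cc(OCOC)c(O)c(OC)c1CC=C(C)C
A2 | alternative 1 | 4-hydroxy-3-methoxy-4-[1-(methoxymethoxy)ethenyl]-2-(3-methylbut-2-enyl)cyclobut-2-en-1-one (racemic) | O=C1C(CC=C(C)C)=C(OC)C1(O)C(=C)OCOC
A3 | alternative 2 | 5,7-dimethoxy-6-(3-methylbut-2-enyl)-3-(2,4,5-trimethoxyphenyl)chromen-4-one | COc1cc2occ(-c3cc(OC)c(OC)cc3OC)c(=O)c2c(OC)c1CC=C(C)C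
A4 | alternative 2 | 3,5-dimethoxy-4-(3-methylbut-2-enyl)-2-(trimethylsilyl)phenyl trifluoromethanesulfonate | COc1cc(OS(=O)(=O)C(F)(F)F)c([Si](C)(C)C)c(OC)c1CC=C(C)C
A5 | alternative 2 | methyl 3-hydroxy-2-(2,4,5-trimethoxyphenyl)prop-2-enoate | COC(=O)C(=CO)c1cc(OC)c(OC)cc1OC
A6 | alternative 3 | 3-(2-hydroxy-4,5-dimethoxyphenyl)-7-methoxy-5,8-bis(methoxymethoxy)-6-(3-methylbut-2-enyl)chromen-4-one | COCOc1c(CC=C(C)C)c(OC)c(OCOC)c2occ(-c3cc(OC)c(OC)cc3O)c(=O)c12
A7 | alternative 3 | 3-ethynyl-7-methoxy-5,8-bis(methoxymethoxy)-6-(3-methylbut-2-enyl)chromen-4-one | COCOc1c(CC=C(C)C)c(OC)c(OCOC)c2occ(C#C)c(=O)c12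
A8 | alternative 3 | pentacarbonyl[methoxy(1-methoxyvinyl)carbene]chromium, (CO)5Cr=C(OMe)C(OMe)=CH2 | COC(=C)C(OC)=[Cr](=C=O)(=C=O)(=C=O)(=C=O)=C=O
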